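**Retrosynthetic overview**
1. Ester C–O bond: target 22 ⇒ alcohol 17 + silyl-protected 4-hydroxybenzoyl chloride 20; 17 ⇐ ketone 16 by hydride addition anti to the angular methyl.
2. 16 ⇐ dienone 14 ⇐ cycloadduct 13: the ring alkene is moved from C7=C8 to C6=C7 by dehydrogenation and 1,6-reduction.
3. Key step: 13 ⇐ acyclic epoxy enolsilane 12. The five- and the seven-membered ring form together (bonds C3a–C8a and C5–C6) in an intramolecular (4+3) cycloaddition; the epoxide supplies the tertiary carbinol C3 and, with inversion, C3a.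
4. 12 ⇐ Z-enone 8 (asymmetric reduction, hydroxyl-directed epoxidation, oxidation, enol silylation); 8 ⇐ enyne 6 by isopropylcopper carbometalation/acylation.
5. 6 ⇐ pent-4-yn-1-ol 1 + (E)-1-bromopropene 2 (carboalumination/cross-coupling, oxidation, alkyne homologation).

Assumption: the SMILES is taken literally, i.e. (3S,3aS,4R,8aR) in azulene numbering (used throughout): trans ring fusion, 3-OH syn to H-3a, ester oxygen syn to the 8a-methyl.

**Step 1**
Reactants: 1 pent-4-yn-1-ol; 2 (E)-1-bromoprop-1-ene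
Product: 4 (4E,6E)-4-methylocta-4,6-dien-1-ol, via alkenylalane 3 (not isolated)
Conditions: Me3Al (3 equiv), Cp2ZrCl2 (0.25 equiv), CH2Cl2, 0 °C to rt; then 2, Pd(PPh3)4 (5 mol%), ZnCl2 (cat.), THF, rt; aq. HCl
Reagents that add atoms: trimethylaluminium C[Al](C)C
Why: Negishi zirconium-catalysed carboalumination adds methyl and aluminium syn to the terminal alkyne (E-alkenylalane), and the palladium-catalysed cross-coupling with the E-bromide keeps both alkene geometries, giving the E,E-diene.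

**Step 2**
Reactants: 4 (4E,6E)-4-methylocta-4,6-dien-1-ol
Product: 5 (4E,6E)-4-methylocta-4,6-dienal
Conditions: Dess–Martin periodinane, CH2Cl2, 0 °C to rt
Reagents that add atoms: none
Why: Dess–Martin oxidation of the primary alcohol is neutral and leaves the diene untouched.

**Step 3**
Reactants: 5 (4E,6E)-4-methylocta-4,6-dienal
Product: 6 (5E,7E)-5-methylnona-5,7-dien-1-yne
Conditions: dimethyl (1-diazo-2-oxopropyl)phosphonate, K2CO3, MeOH, 0 °C to rt
Reagents that add atoms: dimethyl (1-diazo-2-oxopropyl)phosphonate CC(=O)C(=[N+]=[N-])P(=O)(OC)OC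
Why: Ohira–Bestmann (Seyferth–Gilbert) homologation turns the aldehyde into the terminal alkyne under mild carbonate conditions that do not isomerise the diene.

**Step 4**
Reactants: 6 (5E,7E)-5-methylnona-5,7-dien-1-yne
Product: 8 (3Z,7E,9E)-7-methyl-4-(propan-2-yl)undeca-3,7,9-trien-2-one, via alkenylcopper 7 (not isolated)
Conditions: iPrMgBr, CuBr·SMe2, Et2O/Me2S, -45 °C; 6, -25 °C; then AcCl, Pd(PPh3)4 (3 mol%), THF, -20 °C to rt
Reagents that add atoms: isopropylmagnesium bromide CC(C)[Mg]Br; acetyl chloride CC(=O)Cl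
Why: Normant carbocupration adds isopropyl and copper syn across the terminal alkyne (isopropyl on the internal carbon), and palladium-catalysed acylation of the alkenylcopper proceeds with retention, so acetyl ends cis to isopropyl (Z-enone).

**Step 5**
Reactants: 8 (3Z,7E,9E)-7-methyl-4-(propan-2-yl)undeca-3,7,9-trien-2-one
Product: 9 (2S,3Z,7E,9E)-7-methyl-4-(propan-2-yl)undeca-3,7,9-trien-2-ol
Conditions: (R)-2-methyl-CBS-oxazaborolidine (0.2 equiv), catecholborane, toluene, -78 °C
Reagents that add atoms: none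
Why: Corey–Bakshi–Shibata reduction treats the alkenyl group as the large and methyl as the small substituent, so the (R)-catalyst gives the (S)-carbinol by clean 1,2-reduction.

**Step 6**
Reactants: 9 (2S,3Z,7E,9E)-7-methyl-4-(propan-2-yl)undeca-3,7,9-trien-2-ol
Product: 10 (1S)-1-[(2R,3S)-3-[(3E,5E)-3-methylhepta-3,5-dien-1-yl]-3-(propan-2-yl)oxiran-2-yl]ethan-1-ol
Conditions: VO(acac)2 (5 mol%), t-BuOOH (decane), CH2Cl2, 0 °C
Reagents that add atoms: tert-butyl hydroperoxide CC(C)(C)OO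
Why: Hydroxyl-directed vanadium-catalysed epoxidation reaches only the allylic alkene, and the Z-isopropyl group enforces the A(1,3)-minimised rotamer (carbinol H in the alkene plane) so oxygen is delivered to the OH face, giving the threo epoxy alcohol (minor erythro isomer removed by chromatography).

**Step 7**
Reactants: 10 (1S)-1-[(2R,3S)-3-[(3E,5E)-3-methylhepta-3,5-dien-1-yl]-3-(propan-2-yl)oxiran-2-yl]ethan-1-ol
Product: 11 1-[(2S,3S)-3-[(3E,5E)-3-methylhepta-3,5-dien-1-yl]-3-(propan-2-yl)oxiran-2-yl]ethan-1-one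
Conditions: Dess–Martin periodinane, pyridine, CH2Cl2, 0 °C to rt
Reagents that add atoms: none
Why: Buffered Dess–Martin oxidation removes the carbinol centre, which has done its directing job, and leaves the two epoxide stereocentres intact.

**Step 8**
Reactants: 11 1-[(2S,3S)-3-[(3E,5E)-3-methylhepta-3,5-dien-1-yl]-3-(propan-2-yl)oxiran-2-yl]ethan-1-one
Product: 12 triethyl[(1-{(2S,3S)-3-[(3E,5E)-3-methylhepta-3,5-dien-1-yl]-3-(propan-2-yl)oxiran-2-yl}ethenyl)oxy]silane
Conditions: LiN(SiMe3)2, Et3SiCl (in situ quench), THF, -78 °C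
Reagents that add atoms: chlorotriethylsilane CC[Si](Cl)(CC)CC
Why: Kinetic deprotonation can only occur at the methyl group (the other alpha carbon is the epoxide carbon), so O-silylation gives the terminal enol silane.

**Step 9**
Reactants: 12 triethyl[(1-{(2S,3S)-3-[(3E,5E)-3-methylhepta-3,5-dien-1-yl]-3-(propan-2-yl)oxiran-2-yl}ethenyl)oxy]silane
Product: 13 (3S,3aR,6R,8aR)-6,8a-dimethyl-3-(propan-2-yl)-3-[(triethylsilyl)oxy]-2,3,3a,5,6,8a-hexahydroazulen-4(1H)-one
Conditions: Et3SiOTf (20 mol%), CH2Cl2, -78 °C; Et3N quench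
Reagents that add atoms: none
Why: Proposed new method: the silyl triflate silylates the epoxide oxygen, the tethered diene terminus (future C8a) attacks the allylic epoxide carbon anti to the leaving oxygen (inversion at C3a, C3 carried over unchanged) and the enol silane carbon C5 closes onto the resulting allyl cation at C6, so both rings form at once; with the E-diene (tether outside) and the silyloxy group syn to C3 only the extended arrangement, which keeps the bulky silyloxy group away from the diene, leads to the required trans fusion; the closest known reaction type is the silyl-triflate-catalysed, epoxide-stereospecific intramolecular (4+3) cycloaddition of enantioenriched epoxy enolsilanes with tethered furans and simple dienes, and the extension is a 1,1-disubstituted diene terminus that creates the quaternary ring-fusion carbon (the C6 centre is erased in step 10).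

**Step 10**
Reactants: 13 (3S,3aR,6R,8aR)-6,8a-dimethyl-3-(propan-2-yl)-3-[(triethylsilyl)oxy]-2,3,3a,5,6,8a-hexahydroazulen-4(1H)-one
Product: 14 (3S,3aR,8aR)-6,8a-dimethyl-3-(propan-2-yl)-3-[(triethylsilyl)oxy]-2,3,3a,8a-tetrahydroazulen-4(1H)-one
Conditions: IBX, 4-methoxypyridine N-oxide, DMSO, 25 °C
Reagents that add atoms: none
Why: IBX dehydrogenation (Nicolaou) can only desaturate C5–C6, because on the other side C3a is flanked by the quaternary C8a, which gives the linear 2,4-dienone at room temperature.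

**Step 11**
Reactants: 14 (3S,3aR,8aR)-6,8a-dimethyl-3-(propan-2-yl)-3-[(triethylsilyl)oxy]-2,3,3a,8a-tetrahydroazulen-4(1H)-one
Product: 16 (3S,3aR,8aR)-6,8a-dimethyl-3-(propan-2-yl)-3-[(triethylsilyl)oxy]-2,3,3a,5,8,8a-hexahydroazulen-4(1H)-one, via lithium dienolate 15 (not isolated)
Conditions: Li, NH3(l)/THF, t-BuOH (1 equiv), -78 °C; then NH4Cl (solid)
Reagents that add atoms: none
Why: Dissolving-metal reduction of the linear dienone protonates the delta carbon C8 to give the extended dienolate, and kinetic alpha-protonation on quench gives the beta,gamma-unsaturated ketone with the C6=C7 alkene of the target, while C3a is never enolised.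

**Step 12**
Reactants: 16 (3S,3aR,8aR)-6,8a-dimethyl-3-(propan-2-yl)-3-[(triethylsilyl)oxy]-2,3,3a,5,8,8a-hexahydroazulen-4(1H)-one
Product: 17 (3S,3aS,4R,8aR)-6,8a-dimethyl-3-(propan-2-yl)-3-[(triethylsilyl)oxy]-1,2,3,3a,4,5,8,8a-octahydroazulen-4-ol
Conditions: NaBH4, CeCl3·7H2O, MeOH, -40 to 0 °C
Reagents that add atoms: none
Why: Luche reduction delivers hydride from the peripheral face, anti to the 8a-methyl that blocks the inner face, which sets C4 as R (oxygen syn to the 8a-methyl), and the near-neutral cerium medium avoids alkene conjugation and C3a epimerisation.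

**Step 13**
Reactants: 18 4-hydroxybenzoic acid
Product: 20 4-[(tert-butyldimethylsilyl)oxy]benzoyl chloride, via silyl ester 19 (not isolated)
Conditions: t-BuMe2SiCl (2.2 equiv), imidazole, DMF, rt; then (COCl)2, DMF (cat.), CH2Cl2, 0 °C to rt
Reagents that add atoms: tert-butyldimethylsilyl chloride CC(C)(C)[Si](C)(C)Cl; oxalyl chloride ClC(=O)C(Cl)=O
Why: Bis-silylation followed by the oxalyl chloride/DMF conversion of a silyl ester directly into the acid chloride gives the phenol-protected acylating agent under neutral conditions.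

**Step 14**
Reactants: 17 (3S,3aS,4R,8aR)-6,8a-dimethyl-3-(propan-2-yl)-3-[(triethylsilyl)oxy]-1,2,3,3a,4,5,8,8a-octahydroazulen-4-ol; 20 4-[(tert-butyldimethylsilyl)oxy]benzoyl chloride
Product: 21 (3S,3aS,4R,8aR)-6,8a-dimethyl-3-(propan-2-yl)-3-[(triethylsilyl)oxy]-1,2,3,3a,4,5,8,8a-octahydroazulen-4-yl 4-[(tert-butyldimethylsilyl)oxy]benzoate
Conditions: Et3N, DMAP, CH2Cl2, 0 to 40 °C
Reagents that add atoms: none
Why: DMAP-catalysed acylation of the only free hydroxyl (the tertiary one is silylated) forms the ester with retention at C4.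

**Step 15**
Reactants: 21 (3S,3aS,4R,8aR)-6,8a-dimethyl-3-(propan-2-yl)-3-[(triethylsilyl)oxy]-1,2,3,3a,4,5,8,8a-octahydroazulen-4-yl 4-[(tert-butyldimethylsilyl)oxy]benzoate
Product: 22 (3S,3aS,4R,8aR)-3-hydroxy-6,8a-dimethyl-3-(propan-2-yl)-1,2,3,3a,4,5,8,8a-octahydroazulen-4-yl 4-hydroxybenzoate
Conditions: HF·pyridine, pyridine, THF, 0 °C to rt
Reagents that add atoms: none
Why: Fluoride desilylation removes the phenolic and the tertiary silyl ether in one operation without touching the ester, the alkene or any stereocentre.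

**Compound list**
1 | pent-4-yn-1-ol | C#CCCCO | starting material
2 | (E)-1-bromoprop-1-ene | C/C=C/Br | starting material
3 | dimethyl[(1E)-5-[(dimethylalumanyl)oxy]-2-methylpent-1-en-1-yl]alumane (alkenylalane) | C[Al](C)OCCC/C(C)=C/[Al](C)C | intermediate (not isolated)
4 | (4E,6E)-4-methylocta-4,6-dien-1-ol | OCCC/C(C)=C/C=C/C | intermediate
5 | (4E,6E)-4-methylocta-4,6-dienal | O=CCC/C(C)=C/C=C/C | intermediate
6 | (5E,7E)-5-methylnona-5,7-dien-1-yne | C#CCC/C(C)=C/C=C/C | intermediate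
7 | [(1Z,5E,7E)-5-methyl-2-(propan-2-yl)nona-1,5,7-trien-1-yl]copper (alkenylcopper, MgBr2 complex) | [Cu]/C=C(\C(C)C)CC/C(C)=C/C=C/C | intermediate (not isolated)
8 | (3Z,7E,9E)-7-methyl-4-(propan-2-yl)undeca-3,7,9-trien-2-one | CC(=O)/C=C(\C(C)C)CC/C(C)=C/C=C/C | intermediate
9 | (2S,3Z,7E,9E)-7-methyl-4-(propan-2-yl)undeca-3,7,9-trien-2-ol | C[C@H](O)/C=C(\C(C)C)CC/C(C)=C/C=C/C | intermediate
10 | (1S)-1-[(2R,3S)-3-[(3E,5E)-3-methylhepta-3,5-dien-1-yl]-3-(propan-2-yl)oxiran-2-yl]ethan-1-ol | C[C@H](O)[C@H]1O[C@]1(C(C)C)CC/C(C)=C/C=C/C | intermediate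
11 | 1-[(2S,3S)-3-[(3E,5E)-3-methylhepta-3,5-dien-1-yl]-3-(propan-2-yl)oxiran-2-yl]ethan-1-one | CC(=O)[C@H]1O[C@]1(C(C)C)CC/C(C)=C/C=C/C | intermediate
12 | triethyl[(1-{(2S,3S)-3-[(3E,5E)-3-methylhepta-3,5-dien-1-yl]-3-(propan-2-yl)oxiran-2-yl}ethenyl)oxy]silane | C=C(O[Si](CC)(CC)CC)[C@H]1O[C@]1(C(C)C)CC/C(C)=C/C=C/C | intermediate
13 | (3S,3aR,6R,8aR)-6,8a-dimethyl-3-(propan-2-yl)-3-[(triethylsilyl)oxy]-2,3,3a,5,6,8a-hexahydroazulen-4(1H)-one | C[C@H]1C=C[C@@]2(C)CC[C@](O[Si](CC)(CC)CC)(C(C)C)[C@@H]2C(=O)C1 | intermediate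
14 | (3S,3aR,8aR)-6,8a-dimethyl-3-(propan-2-yl)-3-[(triethylsilyl)oxy]-2,3,3a,8a-tetrahydroazulen-4(1H)-one | CC1=CC(=O)[C@H]2[C@@](O[Si](CC)(CC)CC)(C(C)C)CC[C@]2(C)C=C1 | intermediate
15 | lithium (3S,3aS,8aR)-6,8a-dimethyl-3-(propan-2-yl)-3-[(triethylsilyl)oxy]-1,2,3,3a,8,8a-hexahydroazulen-4-olate | CC1=CC[C@@]2(C)CC[C@](O[Si](CC)(CC)CC)(C(C)C)[C@@H]2C([O-])=C1.[Li+] | intermediate (not isolated)
16 | (3S,3aR,8aR)-6,8a-dimethyl-3-(propan-2-yl)-3-[(triethylsilyl)oxy]-2,3,3a,5,8,8a-hexahydroazulen-4(1H)-one | CC1=CC[C@@]2(C)CC[C@](O[Si](CC)(CC)CC)(C(C)C)[C@@H]2C(=O)C1 | intermediate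
17 | (3S,3aS,4R,8aR)-6,8a-dimethyl-3-(propan-2-yl)-3-[(triethylsilyl)oxy]-1,2,3,3a,4,5,8,8a-octahydroazulen-4-ol | CC1=CC[C@@]2(C)CC[C@](O[Si](CC)(CC)CC)(C(C)C)[C@@H]2[C@H](O)C1 | intermediate
18 | 4-hydroxybenzoic acid | OC(=O)c1ccc(O)cc1 | starting material
19 | tert-butyldimethylsilyl 4-[(tert-butyldimethylsilyl)oxy]benzoate | CC(C)(C)[Si](C)(C)OC(=O)c1ccc(O[Si](C)(C)C(C)(C)C)cc1 | intermediate (not isolated)
20 | 4-[(tert-butyldimethylsilyl)oxy]benzoyl chloride | CC(C)(C)[Si](C)(C)Oc1ccc(cc1)C(Cl)=O | intermediate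
21 | (3S,3aS,4R,8aR)-6,8a-dimethyl-3-(propan-2-yl)-3-[(triethylsilyl)oxy]-1,2,3,3a,4,5,8,8a-octahydroazulen-4-yl 4-[(tert-butyldimethylsilyl)oxy]benzoate | CC1=CC[C@@]2(C)CC[C@](O[Si](CC)(CC)CC)(C(C)C)[C@@H]2[C@H](OC(=O)c2ccc(O[Si](C)(C)C(C)(C)C)cc2)C1 | intermediate
22 | (3S,3aS,4R,8aR)-3-hydroxy-6,8a-dimethyl-3-(propan-2-yl)-1,2,3,3a,4,5,8,8a-octahydroazulen-4-yl 4-hydroxybenzoate | CC1=CC[C@@]2(C)CC[C@](O)(C(C)C)[C@@H]2[C@H](OC(=O)c2ccc(O)cc2)C1 | target

**Total step count:** 15. **Longest linear sequence:** 14 (steps 1–12, 14, 15; step 13 is a side branch).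

**Steps most likely to fail**

Step 9 (key cycloaddition). The fully substituted diene terminus may not engage the epoxide, and the compact arrangement would give the cis-fused 8a-epimer; the required isomer places isopropyl, C4 and the 8a-methyl on one face of the cyclopentane, so it may well be the minor product. The fallback sets out from 11 and returns at 13. Reductive opening of the epoxy ketone with SmI2 (THF/MeOH, -90 °C) gives (4R,7E,9E)-4-hydroxy-7-methyl-4-(propan-2-yl)undeca-7,9-dien-2-one F1. Silylation (Et3SiOTf, 2,6-lutidine) gives (4R,7E,9E)-7-methyl-4-(propan-2-yl)-4-[(triethylsilyl)oxy]undeca-7,9-dien-2-one F2. Kinetic enolisation at the methyl group and chlorination with N-chlorosuccinimide gives (4R,7E,9E)-1-chloro-7-methyl-4-(propan-2-yl)-4-[(triethylsilyl)oxy]undeca-7,9-dien-2-one F3. Dehydrochlorination with NaOCH2CF3 in CF3CH2OH then generates a free oxyallyl cation (Föhlisch-type) for the intramolecular (4+3) cycloaddition. Here the stereochemistry is controlled by the silyloxy-bearing centre instead of by stereospecific epoxide opening, so 13 must be separated from its diastereomers.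

Step 4 (isopropylcopper carbometalation/acylation). A secondary alkylcopper may add sluggishly, and the Z-enone may partly isomerise. The fallback sets out from 6 and returns at 9, which also makes step 5 unnecessary. Lithiation of 6 (n-BuLi) and acylation with N-methoxy-N-methylacetamide gives (7E,9E)-7-methylundeca-7,9-dien-3-yn-2-one F4. Noyori transfer hydrogenation with RuCl(p-cymene)[(S,S)-TsDPEN] in iPrOH gives (2S,7E,9E)-7-methylundeca-7,9-dien-3-yn-2-ol F5. Hydroxyl-directed trans-hydroalumination with NaAlH2(OCH2CH2OMe)2 followed by iodine gives (2S,3Z,7E,9E)-4-iodo-7-methylundeca-3,7,9-trien-2-ol F6. Negishi coupling with iPrZnBr (Pd(OAc)2, CPhos) with retention of alkene geometry gives 9.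

Step 11 (1,6-reduction and kinetic protonation). Competing 1,4-reduction, over-reduction or conjugation of the product are possible. The fallback sets out from 14 and returns at 17, bypassing 16 and step 12. Luche 1,2-reduction (NaBH4, CeCl3·7H2O, MeOH) gives (3S,3aS,4R,8aR)-6,8a-dimethyl-3-(propan-2-yl)-3-[(triethylsilyl)oxy]-1,2,3,3a,4,8a-hexahydroazulen-4-ol F7. 1,4-Hydrogenation of its s-cis cycloheptadiene with H2 and (C10H8)Cr(CO)3 (naphthalene complex) adds hydrogen at C5 and C8 and leaves the C6=C7 alkene, giving 17.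

**Further compounds**
F1 | step 9 | (4R,7E,9E)-4-hydroxy-7-methyl-4-(propan-2-yl)undeca-7,9-dien-2-one | CC(=O)C[C@@](O)(C(C)C)CC/C(C)=C/C=C/C
F2 | step 9 | (4R,7E,9E)-7-methyl-4-(propan-2-yl)-4-[(triethylsilyl)oxy]undeca-7,9-dien-2-one | CC(=O)C[C@@](O[Si](CC)(CC)CC)(C(C)C)CC/C(C)=C/C=C/C
F3 | step 9 | (4R,7E,9E)-1-chloro-7-methyl-4-(propan-2-yl)-4-[(triethylsilyl)oxy]undeca-7,9-dien-2-one | ClCC(=O)C[C@@](O[Si](CC)(CC)CC)(C(C)C)CC/C(C)=C/C=C/C
F4 | step 4 | (7E,9E)-7-methylundeca-7,9-dien-3-yn-2-one | CC(=O)C#CCC/C(C)=C/C=C/C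
F5 | step 4 | (2S,7E,9E)-7-methylundeca-7,9-dien-3-yn-2-ol | C[C@H](O)C#CCC/C(C)=C/C=C/C
F6 | step 4 | (2S,3Z,7E,9E)-4-iodo-7-methylundeca-3,7,9-trien-2-ol | C[C@H](O)/C=C(\I)CC/C(C)=C/C=C/C
F7 | step 11 | (3S,3aS,4R,8aR)-6,8a-dimethyl-3-(propan-2-yl)-3-[(triethylsilyl)oxy]-1,2,3,3a,4,8a-hexahydroazulen-4-ol | CC1=C[C@@H](O)[C@H]2[C@@](O[Si](CC)(CC)CC)(C(C)C)CC[C@]2(C)C=C1
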